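**Plan**

1. Feature: in ring A (C1 carbonyl, C2 with the benzofuranylmethyl arm, C3, quaternary C4, C5, C6) the O-bearing carbons C4 and C5 are neighbours. At the ketol level (C4 tertiary carbinol, C5 ketone) they form an acyloin, so C4–C5 is cut to a C5 aldehyde and a C4 ketone held cis on the C2=C3 alkene.
2. Further cuts: aryl O–Si; styryl CH–Ph (Suzuki); CH=CHCl (cross-metathesis); C1=O (bis-allylic oxidation); both ring A O–CH3 bonds; C4–CH2 of the allyl group (Grignard on a Weinreb amide); C2–CH2 of the linker (alkenylboronate plus benzylic bromide); benzofuran C2–CH2, O1–C2 and C3–C3a.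
3. Forward: the benzofuran ring is built first from vanillin and 2-bromoacetophenone. The chain from 4-pentyn-1-ol is joined to it by Suzuki coupling, extended to the allyl ketone and oxidised to the keto-aldehyde. Ring A closes last by a carbene benzoin reaction, followed by methylations, chloroalkene formation, C1 oxidation, phenylation and desilylation.
4. Stereochemistry: C4 (R) comes from the chiral aminoindanol triazolium carbene in the ring closure. The cis C2=C3 geometry comes from syn borylcupration of an ynamide and stereoretentive coupling. The Z-styryl unit comes from Z-selective metathesis and stereoretentive Suzuki coupling.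

Key step: step 14

Assumption: the (5aR,10bS) enantiomer of the aminoindanol triazolium salt is taken to deliver the (R)-carbinol at C4; should it induce the opposite sense, its (5aS,10bR) mirror image is used instead.

Ring A atoms are numbered C1–C6 as in the target throughout.

**Route**

Step 1
Reactants: 1 vanillin (4-hydroxy-3-methoxybenzaldehyde)
Product: 2 3-methoxy-4-(triisopropylsilyloxy)benzaldehyde
Conditions: TIPSCl, imidazole, DMF, 23 °C
Reagents that add atoms: chlorotriisopropylsilane (TIPSCl), CC(C)[Si](Cl)(C(C)C)C(C)C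
Why: Imidazole-mediated silylation of the phenol; the bulky triisopropylsilyl ether is chosen because it should survive mild base, acid resin, organolithium at low temperature and aqueous phosphate before fluoride removes it in the last step.

Step 2
Reactants: 2 3-methoxy-4-(triisopropylsilyloxy)benzaldehyde
Product: 4 3-methoxy-4-(triisopropylsilyloxy)phenol, via aryl formate 3 (not isolated)
Conditions: mCPBA, CH2Cl2, 0 to 23 °C; then Et3N (cat.), MeOH, 23 °C
Reagents that add atoms: 3-chloroperoxybenzoic acid (mCPBA), OOC(=O)c1cccc(Cl)c1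
Why: Dakin-type Baeyer–Villiger oxidation in which the electron-rich aryl group migrates to give the formate, which amine-catalysed methanolysis cleaves far faster than the hindered aryl silyl ether.

Step 3
Reactants: 4 3-methoxy-4-(triisopropylsilyloxy)phenol; 5 2-bromoacetophenone
Product: 6 2-[3-methoxy-4-(triisopropylsilyloxy)phenoxy]-1-phenylethan-1-one
Conditions: K2CO3, acetone, 23 °C
Reagents that add atoms: none
Why: Williamson ether synthesis, an SN2 displacement of a primary α-bromo ketone by the phenoxide in an aprotic medium that leaves the silyl ether alone.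

Step 4
Reactants: 6 2-[3-methoxy-4-(triisopropylsilyloxy)phenoxy]-1-phenylethan-1-one
Product: 7 6-methoxy-3-phenyl-5-(triisopropylsilyloxy)-1-benzofuran
Conditions: Amberlyst-15, toluene, 110 °C, Dean–Stark
Reagents that add atoms: none
Why: Acid-catalysed cyclodehydration of an α-aryloxy ketone (intramolecular Friedel–Crafts attack on the protonated ketone, then loss of water); closure should go to the ring position para to OMe, the less hindered of the two activated sites, which gives the 3-phenyl-6-methoxy pattern.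

Step 5
Reactants: 7 6-methoxy-3-phenyl-5-(triisopropylsilyloxy)-1-benzofuran
Product: 9 [6-methoxy-3-phenyl-5-(triisopropylsilyloxy)-1-benzofuran-2-yl]methanol, via 2-lithiobenzofuran 8 (not isolated)
Conditions: n-BuLi, THF, −78 °C; then (CH2O)n, −78 to 23 °C; aq. NH4Cl
Reagents that add atoms: paraformaldehyde (reacts as formaldehyde), C=O
Why: The benzofuran C2–H is the most acidic ring hydrogen and is removed at −78 °C before ortho-lithiation next to OMe can compete; the 2-lithio species then adds to formaldehyde (hydroxymethylation) to install the linker carbon.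

Step 6
Reactants: 9 [6-methoxy-3-phenyl-5-(triisopropylsilyloxy)-1-benzofuran-2-yl]methanol
Product: 10 2-(bromomethyl)-6-methoxy-3-phenyl-5-(triisopropylsilyloxy)-1-benzofuran
Conditions: CBr4, PPh3, CH2Cl2, 0 °C; used at once
Reagents that add atoms: tetrabromomethane, BrC(Br)(Br)Br
Why: Appel bromination under neutral conditions, suited to an electron-rich, acid-sensitive heterobenzylic alcohol.

Step 7
Reactants: 11 4-pentyn-1-ol
Product: 12 tert-butyldimethyl(pent-4-yn-1-yloxy)silane
Conditions: TBSCl, imidazole, CH2Cl2, 23 °C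
Reagents that add atoms: tert-butylchlorodimethylsilane (TBSCl), CC(C)(C)[Si](C)(C)Cl
Why: Standard silylation of the primary alcohol, masking the carbon that becomes the C5 aldehyde.

Step 8
Reactants: 12 tert-butyldimethyl(pent-4-yn-1-yloxy)silane; 13 N-methoxy-N-methylcarbamoyl chloride
Product: 15 6-(tert-butyldimethylsilyloxy)-N-methoxy-N-methylhex-2-ynamide, via lithium acetylide 14 (not isolated)
Conditions: n-BuLi, THF, −78 °C; then 13, −78 to 0 °C
Reagents that add atoms: none
Why: Acylation of a lithium acetylide with a carbamoyl chloride gives the alkynyl Weinreb amide directly; its carbonyl carbon becomes C4 of ring A.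

Step 9
Reactants: 15 6-(tert-butyldimethylsilyloxy)-N-methoxy-N-methylhex-2-ynamide
Product: 16 (2Z)-6-(tert-butyldimethylsilyloxy)-N-methoxy-N-methyl-3-(4,4,5,5-tetramethyl-1,3,2-dioxaborolan-2-yl)hex-2-enamide (boron trans to the carbonyl, silyloxypropyl chain cis to it)
Conditions: B2pin2, CuCl (5 mol%), Xantphos (5 mol%), NaOtBu (10 mol%), MeOH (2 equiv), THF, 23 °C
Reagents that add atoms: bis(pinacolato)diboron, CC1(C)OB(OC1(C)C)B1OC(C)(C)C(C)(C)O1
Why: Copper-catalysed conjugate borylation of an alkynyl carbonyl compound: the borylcopper species adds syn with boron at the β-carbon and methanol protonates the α-alkenylcopper with retention, which fixes the chain cis to the carbonyl as ring closure later requires.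

Step 10
Reactants: 16 the (2Z)-β-boryl enamide; 10 2-(bromomethyl)-6-methoxy-3-phenyl-5-(triisopropylsilyloxy)-1-benzofuran
Product: 17 (2E)-6-(tert-butyldimethylsilyloxy)-N-methoxy-N-methyl-3-{[6-methoxy-3-phenyl-5-(triisopropylsilyloxy)-1-benzofuran-2-yl]methyl}hex-2-enamide (chain still cis to the carbonyl; the descriptor changes only because CH2Ar outranks the chain)
Conditions: PdCl2(dppf) (5 mol%), K3PO4, THF/H2O (10:1), 50 °C
Reagents that add atoms: none
Why: Suzuki–Miyaura coupling of an alkenylboronate with a benzylic bromide; the benzylpalladium intermediate has no β-hydrogen and transmetalation and reductive elimination retain the alkene geometry, forming the C2–CH2 linker bond.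

Step 11
Reactants: 17 the (2E)-silyloxy enamide
Product: 18 (2E)-6-hydroxy-N-methoxy-N-methyl-3-{[6-methoxy-3-phenyl-5-(triisopropylsilyloxy)-1-benzofuran-2-yl]methyl}hex-2-enamide
Conditions: CSA (10 mol%), MeOH/CH2Cl2 (1:1), 0 °C
Reagents that add atoms: none
Why: Acid-catalysed methanolysis cleaves the primary alkyl TBS ether while the far more acid-stable aryl TIPS ether and the Weinreb amide persist; it is done here so that the isomerisation-prone allyl ketone never meets acid.

Step 12
Reactants: 18 the (2E)-hydroxy enamide; 19 allylmagnesium bromide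
Product: 21 (5E)-9-hydroxy-6-{[6-methoxy-3-phenyl-5-(triisopropylsilyloxy)-1-benzofuran-2-yl]methyl}nona-1,5-dien-4-one, via magnesium hemiaminal chelate 20 (not isolated)
Conditions: 19 (3 equiv), THF, −78 °C; aq. NH4Cl, −78 °C
Reagents that add atoms: none
Why: Weinreb ketone synthesis: one equivalent of Grignard reagent is consumed by the hydroxyl, the next adds to the amide, and the magnesium chelate holds the tetrahedral adduct until the cold near-neutral quench, which should release the β,γ-unsaturated ketone without over-addition or conjugation.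

Step 13
Reactants: 21 the (5E)-hydroxy dienone
Product: 22 (4E)-4-{[6-methoxy-3-phenyl-5-(triisopropylsilyloxy)-1-benzofuran-2-yl]methyl}-6-oxonona-4,8-dienal (aldehyde tether and acyl group cis on C2=C3)
Conditions: DMP, CH2Cl2, 0 to 23 °C; used directly
Reagents that add atoms: none
Why: Dess–Martin oxidation converts the primary alcohol to the aldehyde under neutral conditions that do not enolise the skipped dienone.

Step 14
Reactants: 22 the (4E)-keto-aldehyde
Product: 23 (2R)-2-hydroxy-4-{[6-methoxy-3-phenyl-5-(triisopropylsilyloxy)-1-benzofuran-2-yl]methyl}-2-(prop-2-en-1-yl)cyclohex-3-en-1-one (ring A: C5 ketone, C4 tertiary carbinol, C2=C3 alkene)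
Conditions: (5aR,10bS)-2-(pentafluorophenyl)-5a,10b-dihydro-4H,6H-indeno[2,1-b][1,2,4]triazolo[4,3-d][1,4]oxazin-2-ium tetrafluoroborate (15 mol%), NaOAc (15 mol%), THF (0.02 M), 23 °C
Reagents that add atoms: none
Why: Acetate deprotonates the triazolium salt, the carbene adds to the unhindered aliphatic aldehyde (C5) and proton transfer gives the Breslow intermediate, an acyl anion equivalent that attacks the C4 ketone; proton transfer and loss of the carbene then leave the tertiary α-ketol. The closest known reaction type is the enantioselective intramolecular crossed aldehyde–ketone benzoin reaction of keto-aldehydes under chiral bicyclic triazolium carbenes. Ring A closes in a 6-exo-trig mode through the C4–C5 bond. The C4 configuration is set by the catalyst: the indane wall of the aminoindanol backbone shields one face of the Breslow intermediate and the hydrogen bond from its enol OH to the ketone oxygen fixes the approach, so that the ring alkenyl arm (C3) and the allyl-bearing CH2 are told apart and the (R)-carbinol should result. The step needs this closure to win over Stetter addition, aldol reactions and conjugation of the skipped dienone: the cis C2=C3 alkene holds aldehyde and ketone together, Stetter attack at C2 would give a four-membered ring, and a weak acetate base with a strongly acidic pentafluorophenyl triazolium salt keeps enolate concentrations low. High dilution suppresses intermolecular homo-benzoin coupling.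

Step 15
Reactants: 23 the (2R)-ketol
Product: 24 (2R)-2-methoxy-4-{[6-methoxy-3-phenyl-5-(triisopropylsilyloxy)-1-benzofuran-2-yl]methyl}-2-(prop-2-en-1-yl)cyclohex-3-en-1-one
Conditions: MeOTf, 2,6-di-tert-butyl-4-methylpyridine, CH2Cl2, 0 to 40 °C
Reagents that add atoms: methyl trifluoromethanesulfonate (MeOTf), COS(=O)(=O)C(F)(F)F
Why: O-Methylation of the hindered tertiary carbinol with a powerful methylating agent and a non-nucleophilic base avoids any alkoxide, so that neither anionic oxy-Cope rearrangement of the 3-hydroxy-1,5-diene nor an α-ketol shift nor enolate C-methylation can occur.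

Step 16
Reactants: 24 the (2R)-methoxy ketone
Product: 26 2-{[(3R)-3,4-dimethoxy-3-(prop-2-en-1-yl)cyclohexa-1,4-dien-1-yl]methyl}-6-methoxy-3-phenyl-5-(triisopropylsilyloxy)-1-benzofuran, via potassium enolate 25 (not isolated)
Conditions: KN(SiMe3)2, THF/DMPU (4:1), −78 °C; then Me2SO4, −78 to −20 °C; Et3N-buffered work-up
Reagents that add atoms: dimethyl sulfate, COS(=O)(=O)OC
Why: The C5 ketone can enolise only toward C6 because C4 is quaternary, and a dissociated potassium enolate in a dipolar medium should react with the hard electrophile dimethyl sulfate at oxygen (enolate O-alkylation), giving the C5 methyl enol ether without regiochemical doubt.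

Step 17
Reactants: 26 the allyl dimethoxy diene; 27 (Z)-1,2-dichloroethene
Product: 28 2-{[(3R)-3-[(2Z)-3-chloroprop-2-en-1-yl]-3,4-dimethoxycyclohexa-1,4-dien-1-yl]methyl}-6-methoxy-3-phenyl-5-(triisopropylsilyloxy)-1-benzofuran
Conditions: Mo(NC6F5)(CHCMe2Ph)(2,5-Me2C4H2N)(O-2,6-(2,4,6-iPr3C6H2)2C6H3) (5 mol%), 27 (5 equiv), C6H6, 22 °C
Reagents that add atoms: none
Why: Z-selective olefin cross-metathesis with a molybdenum monoaryloxide pyrrolide alkylidene, whose large aryloxide forces both metallacyclobutane substituents toward the small imido ligand; only the monosubstituted alkene should react, and at this stage the substrate has no carbonyl or protic group that could destroy the alkylidene.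

Step 18
Reactants: 28 the (Z)-chloroalkenyl diene
Product: 29 (4R)-4-[(2Z)-3-chloroprop-2-en-1-yl]-4,5-dimethoxy-2-{[6-methoxy-3-phenyl-5-(triisopropylsilyloxy)-1-benzofuran-2-yl]methyl}cyclohexa-2,5-dien-1-one
Conditions: Rh2(C6H10NO)4 (dirhodium tetrakis(caprolactamate), 1 mol%), t-BuOOH (5 equiv), K2CO3 (0.5 equiv), CH2Cl2, 23 °C
Reagents that add atoms: tert-butyl hydroperoxide, CC(C)(C)OO
Why: Radical allylic oxidation by tert-butylperoxyl radicals; the C1 methylene, flanked by the enol ether and the C2=C3 alkene, carries the weakest C–H bonds in the molecule (weaker than the allylic, heterobenzylic linker CH2), C4 is quaternary so the dienyl radical cannot aromatise, and the same bis-allylic oxidation is established for 1-methoxy-1,4-cyclohexadienes that carry a quaternary carbon.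

Step 19
Reactants: 29 the (Z)-chloroalkenyl dienone; 30 phenylboronic acid
Product: 31 (4R)-4,5-dimethoxy-2-{[6-methoxy-3-phenyl-5-(triisopropylsilyloxy)-1-benzofuran-2-yl]methyl}-4-[(2Z)-3-phenylprop-2-en-1-yl]cyclohexa-2,5-dien-1-one
Conditions: Pd(OAc)2 (5 mol%), SPhos (10 mol%), K3PO4, toluene/H2O (10:1), 60 °C
Reagents that add atoms: none
Why: Suzuki–Miyaura coupling of an alkenyl chloride, whose oxidative addition to zerovalent palladium is made possible by the electron-rich biaryl phosphine, proceeds with retention of the Z geometry.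

Step 20
Reactants: 31 the silyl-protected target
Product: 32 (4R)-2-[(5-hydroxy-6-methoxy-3-phenyl-1-benzofuran-2-yl)methyl]-4,5-dimethoxy-4-[(2Z)-3-phenylprop-2-en-1-yl]cyclohexa-2,5-dien-1-one (CNP0306784.1)
Conditions: TBAF, AcOH, THF, 0 °C
Reagents that add atoms: none
Why: Fluoride cleaves the aryl silyl ether, and the acetic acid buffer keeps the phenoxide and the dienone away from basic fluoride.

**Compound list**

1 | vanillin | COc1cc(C=O)ccc1O | starting material
2 | 3-methoxy-4-(triisopropylsilyloxy)benzaldehyde | COc1cc(C=O)ccc1O[Si](C(C)C)(C(C)C)C(C)C | intermediate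
3 | 3-methoxy-4-(triisopropylsilyloxy)phenyl formate | COc1cc(OC=O)ccc1O[Si](C(C)C)(C(C)C)C(C)C | intermediate
4 | 3-methoxy-4-(triisopropylsilyloxy)phenol | COc1cc(O)ccc1O[Si](C(C)C)(C(C)C)C(C)C | intermediate
5 | 2-bromoacetophenone | O=C(CBr)c1ccccc1 | starting material
6 | 2-[3-methoxy-4-(triisopropylsilyloxy)phenoxy]-1-phenylethan-1-one | COc1cc(OCC(=O)c2ccccc2)ccc1O[Si](C(C)C)(C(C)C)C(C)C | intermediate
7 | 6-methoxy-3-phenyl-5-(triisopropylsilyloxy)-1-benzofuran | c1oc2cc(OC)c(O[Si](C(C)C)(C(C)C)C(C)C)cc2c1-c1ccccc1 | intermediate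
8 | 2-lithio-6-methoxy-3-phenyl-5-(triisopropylsilyloxy)-1-benzofuran | [Li]c1oc2cc(OC)c(O[Si](C(C)C)(C(C)C)C(C)C)cc2c1-c1ccccc1 | intermediate
9 | [6-methoxy-3-phenyl-5-(triisopropylsilyloxy)-1-benzofuran-2-yl]methanol | OCc1oc2cc(OC)c(O[Si](C(C)C)(C(C)C)C(C)C)cc2c1-c1ccccc1 | intermediate
10 | 2-(bromomethyl)-6-methoxy-3-phenyl-5-(triisopropylsilyloxy)-1-benzofuran | BrCc1oc2cc(OC)c(O[Si](C(C)C)(C(C)C)C(C)C)cc2c1-c1ccccc1 | intermediate
11 | 4-pentyn-1-ol | C#CCCCO | starting material
12 | tert-butyldimethyl(pent-4-yn-1-yloxy)silane | C#CCCCO[Si](C)(C)C(C)(C)C | intermediate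
13 | N-methoxy-N-methylcarbamoyl chloride | CON(C)C(Cl)=O | starting material
14 | lithium acetylide of 12 | [Li]C#CCCCO[Si](C)(C)C(C)(C)C | intermediate
15 | 6-(tert-butyldimethylsilyloxy)-N-methoxy-N-methylhex-2-ynamide | CON(C)C(=O)C#CCCCO[Si](C)(C)C(C)(C)C | intermediate
16 | (2Z)-6-(tert-butyldimethylsilyloxy)-N-methoxy-N-methyl-3-(4,4,5,5-tetramethyl-1,3,2-dioxaborolan-2-yl)hex-2-enamide | CON(C)C(=O)/C=C(\CCCO[Si](C)(C)C(C)(C)C)B1OC(C)(C)C(C)(C)O1 | intermediate
17 | (2E)-6-(tert-butyldimethylsilyloxy)-N-methoxy-N-methyl-3-{[6-methoxy-3-phenyl-5-(triisopropylsilyloxy)-1-benzofuran-2-yl]methyl}hex-2-enamide | CON(C)C(=O)/C=C(\CCCO[Si](C)(C)C(C)(C)C)Cc1oc2cc(OC)c(O[Si](C(C)C)(C(C)C)C(C)C)cc2c1-c1ccccc1 | intermediate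
18 | (2E)-6-hydroxy-N-methoxy-N-methyl-3-{[6-methoxy-3-phenyl-5-(triisopropylsilyloxy)-1-benzofuran-2-yl]methyl}hex-2-enamide | CON(C)C(=O)/C=C(\CCCO)Cc1oc2cc(OC)c(O[Si](C(C)C)(C(C)C)C(C)C)cc2c1-c1ccccc1 | intermediate
19 | allylmagnesium bromide | C=CC[Mg]Br | starting material
20 | bis(bromomagnesium) salt of the tetrahedral allyl adduct of 18 | C=CCC(O[Mg]Br)(N(C)OC)/C=C(\CCCO[Mg]Br)Cc1oc2cc(OC)c(O[Si](C(C)C)(C(C)C)C(C)C)cc2c1-c1ccccc1 | intermediate
21 | (5E)-9-hydroxy-6-{[6-methoxy-3-phenyl-5-(triisopropylsilyloxy)-1-benzofuran-2-yl]methyl}nona-1,5-dien-4-one | C=CCC(=O)/C=C(\CCCO)Cc1oc2cc(OC)c(O[Si](C(C)C)(C(C)C)C(C)C)cc2c1-c1ccccc1 | intermediate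
22 | (4E)-4-{[6-methoxy-3-phenyl-5-(triisopropylsilyloxy)-1-benzofuran-2-yl]methyl}-6-oxonona-4,8-dienal | O=CCC/C(Cc1oc2cc(OC)c(O[Si](C(C)C)(C(C)C)C(C)C)cc2c1-c1ccccc1)=C\C(=O)CC=C | intermediate
23 | (2R)-2-hydroxy-4-{[6-methoxy-3-phenyl-5-(triisopropylsilyloxy)-1-benzofuran-2-yl]methyl}-2-(prop-2-en-1-yl)cyclohex-3-en-1-one | O=C1CCC(Cc2oc3cc(OC)c(O[Si](C(C)C)(C(C)C)C(C)C)cc3c2-c2ccccc2)=C[C@@]1(CC=C)O | intermediate
24 | (2R)-2-methoxy-4-{[6-methoxy-3-phenyl-5-(triisopropylsilyloxy)-1-benzofuran-2-yl]methyl}-2-(prop-2-en-1-yl)cyclohex-3-en-1-one | O=C1CCC(Cc2oc3cc(OC)c(O[Si](C(C)C)(C(C)C)C(C)C)cc3c2-c2ccccc2)=C[C@@]1(CC=C)OC | intermediate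
25 | potassium enolate of 24 | [K+].[O-]C1=CCC(Cc2oc3cc(OC)c(O[Si](C(C)C)(C(C)C)C(C)C)cc3c2-c2ccccc2)=C[C@@]1(CC=C)OC | intermediate
26 | 2-{[(3R)-3,4-dimethoxy-3-(prop-2-en-1-yl)cyclohexa-1,4-dien-1-yl]methyl}-6-methoxy-3-phenyl-5-(triisopropylsilyloxy)-1-benzofuran | COC1=CCC(Cc2oc3cc(OC)c(O[Si](C(C)C)(C(C)C)C(C)C)cc3c2-c2ccccc2)=C[C@@]1(CC=C)OC | intermediate
27 | (Z)-1,2-dichloroethene | Cl/C=C\Cl | starting material
28 | 2-{[(3R)-3-[(2Z)-3-chloroprop-2-en-1-yl]-3,4-dimethoxycyclohexa-1,4-dien-1-yl]methyl}-6-methoxy-3-phenyl-5-(triisopropylsilyloxy)-1-benzofuran | COC1=CCC(Cc2oc3cc(OC)c(O[Si](C(C)C)(C(C)C)C(C)C)cc3c2-c2ccccc2)=C[C@@]1(C/C=C\Cl)OC | intermediate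
29 | (4R)-4-[(2Z)-3-chloroprop-2-en-1-yl]-4,5-dimethoxy-2-{[6-methoxy-3-phenyl-5-(triisopropylsilyloxy)-1-benzofuran-2-yl]methyl}cyclohexa-2,5-dien-1-one | COC1=CC(=O)C(Cc2oc3cc(OC)c(O[Si](C(C)C)(C(C)C)C(C)C)cc3c2-c2ccccc2)=C[C@@]1(C/C=C\Cl)OC | intermediate
30 | phenylboronic acid | OB(O)c1ccccc1 | starting material
31 | (4R)-4,5-dimethoxy-2-{[6-methoxy-3-phenyl-5-(triisopropylsilyloxy)-1-benzofuran-2-yl]methyl}-4-[(2Z)-3-phenylprop-2-en-1-yl]cyclohexa-2,5-dien-1-one | COC1=CC(=O)C(Cc2oc3cc(OC)c(O[Si](C(C)C)(C(C)C)C(C)C)cc3c2-c2ccccc2)=C[C@@]1(C/C=C\c1ccccc1)OC | intermediate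
32 | (4R)-2-[(5-hydroxy-6-methoxy-3-phenyl-1-benzofuran-2-yl)methyl]-4,5-dimethoxy-4-[(2Z)-3-phenylprop-2-en-1-yl]cyclohexa-2,5-dien-1-one | COC1=CC(=O)C(Cc2oc3cc(OC)c(O)cc3c2-c2ccccc2)=C[C@@]1(C/C=C\c1ccccc1)OC | target

**Step count and risks**

Total step count: 20. Longest linear sequence: 17 steps (steps 1–6 and 10–20, from vanillin).

The three steps most likely to fail:

Step 14. The carbene may not tell the two faces of the C4 ketone apart, since the ring alkenyl CH and the allylic CH2 differ little in size, or base-mediated conjugation and aldol closure may outrun formation of the acyl anion equivalent. The fallback gives up catalyst control in favour of resolution. Setting out from 22, the same closure is run with the achiral carbene from 2-mesityl-6,7-dihydro-5H-pyrrolo[2,1-c][1,2,4]triazol-2-ium chloride and NaOAc in THF to give racemic 2-hydroxy-4-{[6-methoxy-3-phenyl-5-(triisopropylsilyloxy)-1-benzofuran-2-yl]methyl}-2-(prop-2-en-1-yl)cyclohex-3-en-1-one F1. Its enantiomers are separated by preparative HPLC on a polysaccharide-based chiral stationary phase, and the (R)-enantiomer is 23, where the route is rejoined.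

Step 16. Methylation of the enolate at carbon C6 may compete with methylation at oxygen, and the enol ether may hydrolyse on isolation. The fallback replaces enolate alkylation by ketalisation and elimination. Setting out from 24, HC(OMe)3 and CSA in MeOH should give the dimethyl ketal 2-{[(3R)-3,4,4-trimethoxy-3-(prop-2-en-1-yl)cyclohex-1-en-1-yl]methyl}-6-methoxy-3-phenyl-5-(triisopropylsilyloxy)-1-benzofuran F2. Treatment with TMSOTf and iPr2NEt in CH2Cl2 then removes methanol toward C6, the only side that carries hydrogen, and the route is rejoined at 26.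

Step 17. The moisture-sensitive molybdenum alkylidene may be deactivated by the polyether substrate, or secondary metathesis may erode the Z geometry. The fallback builds the Z-haloalkene by carbonyl olefination instead, setting out from 24 and returning at 31.
- Oxidative cleavage of the terminal alkene with OsO4 (cat.), NaIO4 and 2,6-lutidine in dioxane/H2O should give the aldehyde 2-[(1R)-1-methoxy-3-{[6-methoxy-3-phenyl-5-(triisopropylsilyloxy)-1-benzofuran-2-yl]methyl}-6-oxocyclohex-2-en-1-yl]acetaldehyde F3.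
- Stork–Zhao olefination with the ylide from (iodomethyl)triphenylphosphonium iodide and NaN(SiMe3)2 in THF/DMPU at −78 °C should give the (Z)-alkenyl iodide (2R)-2-[(2Z)-3-iodoprop-2-en-1-yl]-2-methoxy-4-{[6-methoxy-3-phenyl-5-(triisopropylsilyloxy)-1-benzofuran-2-yl]methyl}cyclohex-3-en-1-one F4.
- Enolate O-methylation under the conditions of step 16 leads to the iodo enol ether 2-{[(3R)-3-[(2Z)-3-iodoprop-2-en-1-yl]-3,4-dimethoxycyclohexa-1,4-dien-1-yl]methyl}-6-methoxy-3-phenyl-5-(triisopropylsilyloxy)-1-benzofuran F5.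
- C1 oxidation under the conditions of step 18 leads to the iodo dienone (4R)-4-[(2Z)-3-iodoprop-2-en-1-yl]-4,5-dimethoxy-2-{[6-methoxy-3-phenyl-5-(triisopropylsilyloxy)-1-benzofuran-2-yl]methyl}cyclohexa-2,5-dien-1-one F6.
- Suzuki coupling of F6 with 30 (Pd(OAc)2, SPhos, K3PO4) rejoins the route at 31.

Further compounds

F1 | step 14 | racemic 2-hydroxy-4-{[6-methoxy-3-phenyl-5-(triisopropylsilyloxy)-1-benzofuran-2-yl]methyl}-2-(prop-2-en-1-yl)cyclohex-3-en-1-one | O=C1CCC(Cc2oc3cc(OC)c(O[Si](C(C)C)(C(C)C)C(C)C)cc3c2-c2ccccc2)=CC1(CC=C)O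
F2 | step 16 | 2-{[(3R)-3,4,4-trimethoxy-3-(prop-2-en-1-yl)cyclohex-1-en-1-yl]methyl}-6-methoxy-3-phenyl-5-(triisopropylsilyloxy)-1-benzofuran | COC1(OC)CCC(Cc2oc3cc(OC)c(O[Si](C(C)C)(C(C)C)C(C)C)cc3c2-c2ccccc2)=C[C@@]1(CC=C)OC
F3 | step 17 | 2-[(1R)-1-methoxy-3-{[6-methoxy-3-phenyl-5-(triisopropylsilyloxy)-1-benzofuran-2-yl]methyl}-6-oxocyclohex-2-en-1-yl]acetaldehyde | O=C1CCC(Cc2oc3cc(OC)c(O[Si](C(C)C)(C(C)C)C(C)C)cc3c2-c2ccccc2)=C[C@@]1(CC=O)OC
F4 | step 17 | (2R)-2-[(2Z)-3-iodoprop-2-en-1-yl]-2-methoxy-4-{[6-methoxy-3-phenyl-5-(triisopropylsilyloxy)-1-benzofuran-2-yl]methyl}cyclohex-3-en-1-one | O=C1CCC(Cc2oc3cc(OC)c(O[Si](C(C)C)(C(C)C)C(C)C)cc3c2-c2ccccc2)=C[C@@]1(C/C=C\I)OC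
F5 | step 17 | 2-{[(3R)-3-[(2Z)-3-iodoprop-2-en-1-yl]-3,4-dimethoxycyclohexa-1,4-dien-1-yl]methyl}-6-methoxy-3-phenyl-5-(triisopropylsilyloxy)-1-benzofuran | COC1=CCC(Cc2oc3cc(OC)c(O[Si](C(C)C)(C(C)C)C(C)C)cc3c2-c2ccccc2)=C[C@@]1(C/C=C\I)OC
F6 | step 17 | (4R)-4-[(2Z)-3-iodoprop-2-en-1-yl]-4,5-dimethoxy-2-{[6-methoxy-3-phenyl-5-(triisopropylsilyloxy)-1-benzofuran-2-yl]methyl}cyclohexa-2,5-dien-1-one | COC1=CC(=O)C(Cc2oc3cc(OC)c(O[Si](C(C)C)(C(C)C)C(C)C)cc3c2-c2ccccc2)=C[C@@]1(C/C=C\I)OC
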